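**Retrosynthetic overview**
- Oxidise a protected 3-hydroxypropyl chain to give the acid. Make the coumarin ether by Mitsunobu coupling of umbelliferone with a primary cyclopentylmethanol.
- Build the cyclopentylmethanol from a cyclopentanone: Me–C(Me) is set by α-methylenation then face-selective hydrogenation, and CH2OH by Petasis methylenation, hydroboration and epimerisation of the aldehyde to the more stable isomer.
- Set the isobutenyl-bearing carbon and the adjacent quaternary carbon together with one Cu-catalysed asymmetric conjugate addition of isobutenylMgBr to a 2-alkylcyclopentenone, followed by enolate methylation (the proposed new step).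
- No ring is formed in the route. The cyclopentane comes from 2-cyclopentenone (iodination, then B-alkyl Suzuki coupling) and the coumarin from umbelliferone.

Assumptions: umbelliferone, allyl TBS ether, isobutenylMgBr and Cp2TiMe2 are commercial. The CH2OAr-down isomer is taken to be the thermodynamic aldehyde epimer (Step 10).

**Step 1**
Reactants: 1 (cyclopent-2-en-1-one)
Product: 2 (2-iodocyclopent-2-en-1-one)
Conditions: I2, pyridine, CH2Cl2, 0 °C → rt
Reagents that add atoms: iodine, II
Why: Johnson α-iodination of the enone by pyridine addition, iodination and elimination; no stereocentres are formed.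

**Step 2**
Reactants: 2; 3 (allyl tert-butyldimethylsilyl ether)
Product: 4 (2-[3-(TBSO)propyl]cyclopent-2-en-1-one)
Conditions: (i) 3, 9-BBN, THF, rt; (ii) 2, PdCl2(dppf), AsPh3, Cs2CO3, THF/DMF/H2O, rt
Reagents that add atoms: none
Why: In-situ terminal hydroboration of 3 gives a B-alkyl-9-BBN that couples with the α-iodoenone (B-alkyl Suzuki–Miyaura); the TBS ether survives.

**Step 3**
Reactants: 4; 5 (2-methylprop-1-en-1-ylmagnesium bromide)
Product: 6 ((2R,3S)-2-[3-(TBSO)propyl]-2-methyl-3-(2-methylprop-1-en-1-yl)cyclopentan-1-one)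
Conditions: 5 (1.5 equiv), CuBr·SMe2 (5 mol%), (R,S)-Josiphos (6 mol%), MTBE/CH2Cl2, –78 °C; then MeI, DMPU, –78 → 0 °C
Reagents that add atoms: iodomethane, CI
Why: Proposed new method: a chiral Cu–alkenyl species adds 1,4 to the hindered α-alkyl cyclopentenone, with the ligand choosing the face at C3 (S). The resulting tetrasubstituted enolate is regiodefined, and MeI attacks anti to the new isobutenyl group. This gives Me trans and the propyl chain cis to isobutenyl, i.e. a quaternary centre next to a tertiary one set in one pot. The closest known reactions are Cu-catalysed asymmetric addition of Grignards to cyclic enones and three-component conjugate addition/enolate alkylation, not yet shown for α-alkylcyclopentenones with an alkenyl Grignard.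

**Step 4**
Reactants: 6
Product: 7 ((2R,3S)-5-[(dimethylamino)methyl]-2-[3-(TBSO)propyl]-2-methyl-3-(2-methylprop-1-enyl)cyclopentan-1-one, C5 epimer mixture)
Conditions: LDA, THF, –78 °C; then Me2N+=CH2 I–, –78 °C → rt
Reagents that add atoms: Eschenmoser's salt, C=[N+](C)C.[I-]
Why: The quaternary α-carbon leaves only one enolisable position, so Mannich aminomethylation is regiospecific; the C5 stereocentre is destroyed in Step 5.

**Step 5**
Reactants: 7
Product: 8 ((2R,3S)-2-[3-(TBSO)propyl]-2-methyl-5-methylidene-3-(2-methylprop-1-enyl)cyclopentan-1-one)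
Conditions: MeI, CH2Cl2, rt; then aq. NaHCO3 (or DBU), 0 °C → rt; use crude at once
Reagents that add atoms: none (the added methyl leaves as NMe3)
Why: Quaternisation followed by E1cB elimination of NMe3 gives the α-methylene ketone.

**Step 6**
Reactants: 8
Product: 9 ((2R,3S,5S)-2-[3-(TBSO)propyl]-2,5-dimethyl-3-(2-methylprop-1-enyl)cyclopentan-1-one)
Conditions: H2 (1 atm), RhCl(PPh3)3, benzene, rt
Reagents that add atoms: none
Why: Wilkinson hydrogenation reduces the 1,1-disubstituted enone alkene and leaves the trisubstituted isobutenyl group. H2 is delivered to C5 from the face bearing only the C2 methyl (the face opposite the propyl chain and isobutenyl), so the new CH3 ends up cis to both.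

**Step 7**
Reactants: 9
Product: 10 (tert-butyl{3-[(1R,3S,5S)-1,3-dimethyl-2-methylidene-5-(2-methylprop-1-en-1-yl)cyclopentyl]propoxy}dimethylsilane)
Conditions: Cp2TiMe2, toluene/THF, 70 °C, dark
Reagents that add atoms: dimethyltitanocene (delivers CH2), C[Ti](C)(C1C=CC=C1)C1C=CC=C1
Why: Petasis methylenation is non-basic, so the α-stereocentre is not epimerised.

**Step 8**
Reactants: 10
Product: 11 ({(1S,2R,3S,5S)-2-[3-(TBSO)propyl]-2,5-dimethyl-3-(2-methylprop-1-enyl)cyclopentyl}methanol, CH2OH cis to the chain)
Conditions: 9-BBN, THF, 0 °C → rt; then 30% H2O2, 3 M NaOH, 0 °C → rt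
Reagents that add atoms: hydrogen peroxide, OO
Why: Hydroboration–oxidation of the 1,1-disubstituted exocyclic alkene is chemoselective over the trisubstituted alkene; syn addition from the less hindered face gives the kinetic CH2OH epimer, which is corrected in Step 10.

**Step 9**
Reactants: 11
Product: 12 ((1S,2R,3S,5S)-2-[3-(TBSO)propyl]-2,5-dimethyl-3-(2-methylprop-1-enyl)cyclopentane-1-carbaldehyde)
Conditions: Dess–Martin periodinane, NaHCO3, CH2Cl2, rt
Reagents that add atoms: none
Why: Mild oxidation of a primary alcohol leaves the TBS ether and the alkene untouched.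

**Step 10**
Reactants: 12
Product: 13 ((1R,2R,3S,5S)-aldehyde, CHO trans to the C5 methyl and the propyl chain)
Conditions: DBU (0.3 equiv), CH2Cl2, rt, 12 h
Reagents that add atoms: none
Why: Enolisation at the only acidic carbon equilibrates to the isomer with only one cis interaction (with the smaller ring methyl), which is the required C1 configuration; the C5 centre is β to the carbonyl and cannot epimerise.

**Step 11**
Reactants: 13
Product: 14 ({(1R,2R,3S,5S)-2-[3-(TBSO)propyl]-2,5-dimethyl-3-(2-methylprop-1-enyl)cyclopentyl}methanol, CH2OH trans to the chain)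
Conditions: NaBH4, MeOH, 0 °C; separate any minor C1 epimer by chromatography
Reagents that add atoms: none
Why: Carbonyl reduction does not touch the stereocentres.

**Step 12**
Reactants: 14; 15 (umbelliferone, 7-hydroxycoumarin)
Product: 16 (7-{[(1R,2R,3S,5S)-2-(3-TBSO-propyl)-2,5-dimethyl-3-(2-methylprop-1-enyl)cyclopentyl]methoxy}-2H-chromen-2-one)
Conditions: PBu3, ADDP, toluene, 0 → 50 °C
Reagents that add atoms: none
Why: Mitsunobu etherification of the acidic phenol (pKa ≈ 7.8) with a primary alcohol; the reacting carbon is CH2, so no stereocentre is affected.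

**Step 13**
Reactants: 16
Product: 17 (the primary alcohol, TBS removed)
Conditions: HF·pyridine, pyridine/THF, 0 °C → rt
Reagents that add atoms: none
Why: Buffered fluoride desilylation leaves the coumarin lactone (no hydroxide or strong base) and the alkene intact.

**Step 14**
Reactants: 17
Product: 18 (the chain aldehyde)
Conditions: Dess–Martin periodinane, NaHCO3, CH2Cl2, rt
Reagents that add atoms: none
Why: Selective oxidation of the only free alcohol.

**Step 15**
Reactants: 18
Product: 19 (ferulsinaic acid)
Conditions: NaClO2, NaH2PO4, 2-methylbut-2-ene, t-BuOH/H2O, rt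
Reagents that add atoms: sodium chlorite, O=Cl[O-].[Na+] (supplies the new O)
Why: Pinnick oxidation converts the aldehyde to the acid under mildly acidic conditions with a scavenger for HOCl, so the trisubstituted alkene and the coumarin survive.

**Compound list**
1 | cyclopent-2-en-1-one | O=C1C=CCC1 | starting material
2 | 2-iodocyclopent-2-en-1-one | O=C1CCC=C1I | intermediate
3 | tert-butyldimethyl(prop-2-en-1-yloxy)silane | C=CCO[Si](C)(C)C(C)(C)C | starting material
4 | 2-[3-(TBSO)propyl]cyclopent-2-en-1-one | O=C1CCC=C1CCCO[Si](C)(C)C(C)(C)C | intermediate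
5 | 2-methylprop-1-en-1-ylmagnesium bromide | CC(C)=C[Mg]Br | starting material
6 | (2R,3S)-2-[3-(TBSO)propyl]-2-methyl-3-(2-methylprop-1-enyl)cyclopentan-1-one | CC(C)=C[C@@H]1CCC(=O)[C@]1(C)CCCO[Si](C)(C)C(C)(C)C | intermediate
7 | (2R,3S)-5-[(dimethylamino)methyl] analogue of 6 (C5 unspecified) | CC(C)=C[C@@H]1CC(CN(C)C)C(=O)[C@]1(C)CCCO[Si](C)(C)C(C)(C)C | intermediate
8 | (2R,3S)-5-methylidene analogue of 6 | CC(C)=C[C@@H]1CC(=C)C(=O)[C@]1(C)CCCO[Si](C)(C)C(C)(C)C | intermediate
9 | (2R,3S,5S)-2,5-dimethyl analogue of 6 | CC(C)=C[C@@H]1C[C@H](C)C(=O)[C@]1(C)CCCO[Si](C)(C)C(C)(C)C | intermediate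
10 | Petasis alkene (1R,3S,5S) | CC(C)=C[C@@H]1C[C@H](C)C(=C)[C@]1(C)CCCO[Si](C)(C)C(C)(C)C | intermediate
11 | (1S,2R,3S,5S)-cyclopentylmethanol, CH2OH cis to chain | CC(C)=C[C@@H]1C[C@H](C)[C@H](CO)[C@]1(C)CCCO[Si](C)(C)C(C)(C)C | intermediate
12 | (1S,2R,3S,5S)-carbaldehyde | CC(C)=C[C@@H]1C[C@H](C)[C@H](C=O)[C@]1(C)CCCO[Si](C)(C)C(C)(C)C | intermediate
13 | (1R,2R,3S,5S)-carbaldehyde | CC(C)=C[C@@H]1C[C@H](C)[C@@H](C=O)[C@]1(C)CCCO[Si](C)(C)C(C)(C)C | intermediate
14 | (1R,2R,3S,5S)-cyclopentylmethanol | CC(C)=C[C@@H]1C[C@H](C)[C@@H](CO)[C@]1(C)CCCO[Si](C)(C)C(C)(C)C | intermediate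
15 | umbelliferone (7-hydroxy-2H-chromen-2-one) | O=c1ccc2ccc(O)cc2o1 | starting material
16 | coumarin ether of 14 (TBS ether) | CC(C)=C[C@@H]1C[C@H](C)[C@@H](COc2ccc3ccc(=O)oc3c2)[C@]1(C)CCCO[Si](C)(C)C(C)(C)C | intermediate
17 | coumarin ether with free 3-hydroxypropyl chain | CC(C)=C[C@@H]1C[C@H](C)[C@@H](COc2ccc3ccc(=O)oc3c2)[C@]1(C)CCCO | intermediate
18 | coumarin ether with 3-oxopropyl (propanal) chain | CC(C)=C[C@@H]1C[C@H](C)[C@@H](COc2ccc3ccc(=O)oc3c2)[C@]1(C)CCC=O | intermediate
19 | ferulsinaic acid, 3-[(1R,2R,3S,5S)-1,3-dimethyl-5-(2-methylprop-1-en-1-yl)-2-{[(2-oxo-2H-chromen-7-yl)oxy]methyl}cyclopentyl]propanoic acid | CC(C)=C[C@@H]1C[C@H](C)[C@@H](COc2ccc3ccc(=O)oc3c2)[C@]1(C)CCC(=O)O | target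

**Totals**
- Total steps: 15.
- Longest linear sequence: 15 steps (1 → 19); umbelliferone is commercial.

**Three steps most likely to fail**
1. **Step 3 (proposed new step):** α-substituted cyclopentenones are poor substrates for Cu-catalysed asymmetric conjugate addition of alkenyl Grignards, and magnesium enolates alkylate poorly with MeI.
   - Fallback: use known chemistry in two stages. Do racemic CuBr·SMe2/TMSCl conjugate addition, then regenerate the lithium enolate with MeLi and methylate with MeI/HMPA. Then resolve ketone 6 through SAMP/RAMP hydrazone diastereomers or preparative chiral SFC.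
2. **Step 6:** the hydrogenation face selectivity at C5 is uncertain, and Rh–H could isomerise the methylene into conjugation.
   - Fallback: change the mechanism to Magnus-type Mn(dpm)3/PhSiH3 radical conjugate reduction of 8, and separate the C5 epimers after Step 7.
3. **Step 12:** Mitsunobu etherification of a β-branched primary alcohol next to a quaternary centre may be slow.
   - Fallback: reverse the polarity of the coupling. Pd-RockPhos/Cs2CO3 C–O coupling of alcohol 14 with 7-bromocoumarin replaces alkylation of the phenol.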